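How much product stands in this flask at 2.0 h, and how far is the coupling partner from saturation?

the same everywhere: gas 23 mM (held)
- Thursday's: starting material 0.44 M; free catalyst 0.15 mM; run made earlier
- Sunday's: starting material 0.44 M; free catalyst 0.23 mM; run made earlier
- Monday's: starting material 0.88 M; free catalyst 0.31 mM; run made earlier
- flask: starting material 0.44 M; free catalyst 0.31 mM; time 2.0 h

| run | time / min | product / % | starting material / % |
|---|---|---|---|
| Thursday's | 6.00 | 1 | 99 |
| Thursday's | 20.0 | 7 | 96 |
| Thursday's | 30.0 | 7 | 89 |
| Thursday's | 50.0 | 16 | 86 |
| Thursday's | 80.0 | 25 | 75 |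
| Thursday's | 90.0 | 23 | 74 |
| Thursday's | 120 | 35 | 62 |
| Sunday's | 15.0 | 2 | 96 |
| Sunday's | 30.0 | 12 | 89 |
| Sunday's | 50.0 | 20 | 80 |
| Sunday's | 60.0 | 25 | 77 |
| Sunday's | 80.0 | 31 | 67 |
| Sunday's | 90.0 | 39 | 64 |
| Sunday's | 120 | 47 | 54 |
| Monday's | 10.0 | 1 | 98 |
| Monday's | 30.0 | 7 | 91 |
| Monday's | 60.0 | 13 | 84 |
| Monday's | 80.0 | 21 | 80 |
| Monday's | 120 | 27 | 72 |

(readings scatter by 1.5 percentage points)

- at the start none of the gas is in solution
- coupling partner is what gas becomes in solution

- amount of product at 2.0 h, in percent of the starting material charged
- concentration of coupling partner in solution at 2.0 h, in percent of saturation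

The useful quantity is the molar pace: the product made per minute, as a concentration, counted from the start of a run. Monday's run has the flask's catalyst and gas, and its last reading gives this pace:

v = 1.98 mM/min

But Monday's run holds twice the flask's starting material. Sunday's run tests whether that matters. Its pace is 1.76 mM/min up to 50.0 min and 1.72 mM/min up to 120 min, while its starting material falls to 54%. That reads as zero order in starting material, so Monday's pace is carried over to the flask.

The flask's product curve is then a straight line from the start. It crosses the falling starting material at half of the charge:

t = 111 min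

At the asked time it stands at:

[product]/[starting material charged] = 54.0%

The line meets the whole charge at 3.70 h, so the curve has to bend into that level around there. The runs hold no reading of the coupling partner, so no figure for it is reckoned here.

The forecast gave 50% of product (43% to 60%) and 50% of saturation (30% to 70%), holding that “gas transfer is becoming limiting”, and its product lies below the 54.0% reckoned here. The flask gives 55.8% of product and 36.0% of saturation.

    starting material + free catalyst → catalyst intermediate A (k = 3.33 /M/s)
    coupling partner + catalyst intermediate A ⇌ catalyst intermediate B (K = 380 /M, k = 23.8 /M/s)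
    catalyst intermediate B ⇌ by-product + catalyst intermediate C (K = 36.4 M, k = 29.2 /s)
    catalyst intermediate C ⇌ free catalyst + product (K = 1.28 M, k = 0.432 /s)
    gas ⇌ coupling partner, rate k5*(csat - [coupling partner]) (kL = 0.00228 /s)

Gas transfer delivers 3.15 mM/min into an empty solution. In the flask at 0.976 h the coupling partner is made 1.00 times as fast as it is used up, so delivery can be set equal to the pace. That balance leaves 37.1% of saturation; the flask stands at 33.3% at 1.00 h and 36.0% at 2.0 h. The same flask read at 3.0 h lies on the line, with 81.0% reckoned and 81.3% simulated. What the flask lacks at 2.0 h is time: 44% of its starting material is still there, and its product of 55.8% becomes >99.9% at 20.0 h, a gain of 44 percentage points.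

(The runs are calculated for substances that don't exist; scatter was added.)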